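**Strategy.** Everything rests on disconnecting the tetrasubstituted C3=C4 alkene of the furan-2(5H)-one, whose C3 aroyl group (ring A) and C4 aryl group (ring B) are cis and carry the same 3,5-dibromo-4-oxygenated pattern. Syn addition of an arylcopper reagent across C2≡C3 of a racemic methyl 4-silyloxy-5-(4-methoxyphenyl)pent-2-ynoate, followed by capture of the alkenylcopper with the matching aroyl chloride, forms both C–C bonds in one operation and leaves the ester cis to the oxygen-bearing carbon (future C5). Acidic desilylation then closes the lactone, bromination–dehydrobromination installs the (Z)-benzylidene of ring C, and BBr3 unmasks the three phenols.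

Key step: step 7

Remark on the chemistry: compounds 4, 5 and 13–17 are racemic with one enantiomer drawn in the SMILES (the single sp3 stereocentre is erased in step 9); iodine–magnesium exchange with iPrMgCl gives the arylmagnesium chloride, so 11 is drawn as the chloride; the enoate 14 is the (2Z) isomer; ring C is the aryl of the C5 benzylidene, and the furanone is numbered O1, C2(=O), C3, C4, C5.

Step 1
Reactants: 1 methyl propiolate; 2 2-(4-methoxyphenyl)acetaldehyde
Product: 4 rac-methyl 4-hydroxy-5-(4-methoxyphenyl)pent-2-ynoate, via lithium acetylide 3 (not isolated)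
Conditions: LiN(SiMe3)2, THF, −78 °C; then 2 (freshly distilled), −78 °C; AcOH quench at −78 °C
Reagents that add atoms: none
Why: Acetylide 1,2-addition to an aldehyde; the ester-stabilised lithium acetylide formed at −78 °C is weakly basic and should add to the carbonyl faster than it enolises the arylacetaldehyde, and the new carbinol centre forms as a racemate, which is acceptable because it becomes sp2 in step 9.

Step 2
Reactants: 4 rac-methyl 4-hydroxy-5-(4-methoxyphenyl)pent-2-ynoate
Product: 5 rac-methyl 4-[(tert-butyldimethylsilyl)oxy]-5-(4-methoxyphenyl)pent-2-ynoate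
Conditions: TBSOTf, 2,6-lutidine, CH2Cl2, −78 to 0 °C
Reagents that add atoms: tert-butyldimethylsilyl trifluoromethanesulfonate, CC(C)(C)[Si](C)(C)OS(=O)(=O)C(F)(F)F
Why: Silyl ether formation with a silyl triflate and a hindered pyridine base, chosen so that no nucleophilic amine can add to the electron-poor alkyne; the stereocentre is untouched.

Step 3
Reactants: 6 2,6-dibromophenol
Product: 7 2,6-dibromo-4-iodophenol
Conditions: N-iodosuccinimide, TFA (cat.), MeCN, rt
Reagents that add atoms: N-iodosuccinimide, O=C1CCC(=O)N1I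
Why: Electrophilic aromatic iodination; the hydroxyl group directs to the only free activated position (para), both ortho positions being blocked by bromine, and an iodine electrophile cannot displace the bromines.

Step 4
Reactants: 7 2,6-dibromo-4-iodophenol
Product: 8 1,3-dibromo-5-iodo-2-methoxybenzene
Conditions: MeI, K2CO3, DMF, rt
Reagents that add atoms: iodomethane, CI
Why: Williamson ether synthesis; the acidic dibromophenol is fully deprotonated by carbonate and the unhindered methyl electrophile overcomes the flanking bromines.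

Step 5
Reactants: 9 3,5-dibromo-4-methoxybenzoic acid
Product: 10 3,5-dibromo-4-methoxybenzoyl chloride
Conditions: (COCl)2, DMF (cat.), CH2Cl2, 0 °C to rt; evaporate, use crude
Reagents that add atoms: oxalyl chloride, O=C(Cl)C(=O)Cl
Why: Acid chloride formation through the Vilsmeier-type chloroiminium species; the aryl bromides and the methyl ether are inert.

Step 6
Reactants: 8 1,3-dibromo-5-iodo-2-methoxybenzene
Product: 11 (3,5-dibromo-4-methoxyphenyl)magnesium chloride (THF solution, used directly)
Conditions: iPrMgCl, THF, −30 °C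
Reagents that add atoms: isopropylmagnesium chloride, CC(C)[Mg]Cl
Why: Iodine–magnesium exchange; the C–I bond of the electron-poor arene exchanges far faster than the C–Br bonds at low temperature, and the resulting Grignard has no ortho halogen that could eliminate to an aryne.

Step 7
Reactants: 5 rac-methyl 4-[(tert-butyldimethylsilyl)oxy]-5-(4-methoxyphenyl)pent-2-ynoate; 11 (3,5-dibromo-4-methoxyphenyl)magnesium chloride; 10 3,5-dibromo-4-methoxybenzoyl chloride
Product: 14 rac-methyl (2Z)-4-[(tert-butyldimethylsilyl)oxy]-2-(3,5-dibromo-4-methoxybenzoyl)-3-(3,5-dibromo-4-methoxyphenyl)-5-(4-methoxyphenyl)pent-2-enoate, via arylcopper 12 (not isolated), via alkenylcopper 13 (not isolated)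
Conditions: 11 (1.6 equiv), CuBr·SMe2 (1.6 equiv), THF, −40 °C; 5, −78 °C; then 10 (2 equiv), −78 to −40 °C; aq. NH4Cl/NH3
Reagents that add atoms: none
Why: Transmetalation of 11 with CuBr·SMe2 gives the monovalent arylcopper 12, which complexes the alkyne of 5 and delivers its aryl group to the β-carbon (C3 of the ynoate, future C4 of the ring) while copper ends on the α-carbon of the same face, so alkenylcopper 13 has copper cis to the new aryl group; acylation of that carbon–copper bond by 10 then proceeds with retention. The closest known reaction type is the tandem conjugate carbocupration of alkynoates with capture of the α-cuprio ester by acid chlorides, together with organocopper additions to 4-silyloxy-2-alkynoates that lead to 4-substituted butenolides. No ring is closed and no stereocentre is created; the racemic carbinol centre is untouched. The step needs β-regioselectivity, secured by the polarisation of the alkyne by the ester, and retention of the syn geometry, secured by holding the α-cuprio ester at −78 to −40 °C so that it does not equilibrate through the copper allenoate. It also needs chemoselectivity: the mild arylcopper does not exchange with the four aryl bromides, the silyl ether is too poor a leaving group for propargylic substitution to an allene, and the excess of 10 absorbs surplus 12 as a separable diaryl ketone. The outcome is the (2Z)-enoate with rings A and B cis and the ester cis to the silyloxy carbon, set up for lactonisation.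

Step 8
Reactants: 14 rac-methyl (2Z)-4-[(tert-butyldimethylsilyl)oxy]-2-(3,5-dibromo-4-methoxybenzoyl)-3-(3,5-dibromo-4-methoxyphenyl)-5-(4-methoxyphenyl)pent-2-enoate
Product: 16 rac-3-(3,5-dibromo-4-methoxybenzoyl)-4-(3,5-dibromo-4-methoxyphenyl)-5-[(4-methoxyphenyl)methyl]furan-2(5H)-one, via hydroxy ester 15 (not isolated)
Conditions: aq. HF (48%), MeCN, 0 °C to rt
Reagents that add atoms: none
Why: Acidic fluoride desilylation frees the hydroxyl group, which is held cis to the methyl ester across the tetrasubstituted alkene and should lactonise spontaneously by intramolecular transesterification, while the acidic medium avoids deprotonation of the acidic C5–H of the product.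

Step 9
Reactants: 16 rac-3-(3,5-dibromo-4-methoxybenzoyl)-4-(3,5-dibromo-4-methoxyphenyl)-5-[(4-methoxyphenyl)methyl]furan-2(5H)-one
Product: 18 (5Z)-3-(3,5-dibromo-4-methoxybenzoyl)-4-(3,5-dibromo-4-methoxyphenyl)-5-[(4-methoxyphenyl)methylidene]furan-2(5H)-one, via C5 bromide 17 (not isolated)
Conditions: NBS (1.05 equiv), AIBN (cat.), PhCF3, 85 °C; then Et3N, 0 °C to rt, in the dark
Reagents that add atoms: none
Why: Wohl–Ziegler bromination at C5 (tertiary, allylic and α to the ring oxygen) followed by base-induced dehydrobromination toward the benzylic CH2, the sequence known for converting 3-alkylphthalides and 5-alkylbutenolides into their ylidene derivatives; the (Z) alkene is the thermodynamically preferred isomer because ring C avoids ring B on C4, and a benzylic bromide regioisomer would converge on the same alkene by E1cB elimination.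

Step 10
Reactants: 18 (5Z)-3-(3,5-dibromo-4-methoxybenzoyl)-4-(3,5-dibromo-4-methoxyphenyl)-5-[(4-methoxyphenyl)methylidene]furan-2(5H)-one
Product: 19 cadiolide A, (5Z)-3-(3,5-dibromo-4-hydroxybenzoyl)-4-(3,5-dibromo-4-hydroxyphenyl)-5-[(4-hydroxyphenyl)methylidene]furan-2(5H)-one
Conditions: BBr3 (excess), CH2Cl2, −78 °C to rt, in the dark; then H2O
Reagents that add atoms: none
Why: Lewis acid cleavage of aryl methyl ethers; BBr3 coordinates each methoxy oxygen and bromide removes the methyl group by SN2, a reaction that tolerates ylidenebutenolides, diaryl ketones and aryl bromides, and the alkene geometry should be retained when light is excluded.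

**Compound list**

1 | methyl propiolate | C#CC(=O)OC | starting material
2 | 2-(4-methoxyphenyl)acetaldehyde | COc1ccc(CC=O)cc1 | starting material
3 | lithium 3-methoxy-3-oxoprop-1-yn-1-ide (lithiated methyl propiolate, not isolated) | [Li]C#CC(=O)OC | intermediate
4 | rac-methyl 4-hydroxy-5-(4-methoxyphenyl)pent-2-ynoate | COC(=O)C#C[C@@H](Cc1ccc(OC)cc1)O | intermediate
5 | rac-methyl 4-[(tert-butyldimethylsilyl)oxy]-5-(4-methoxyphenyl)pent-2-ynoate | COC(=O)C#C[C@@H](Cc1ccc(OC)cc1)O[Si](C)(C)C(C)(C)C | intermediate
6 | 2,6-dibromophenol | Oc1c(Br)cccc1Br | starting material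
7 | 2,6-dibromo-4-iodophenol | Oc1c(Br)cc(I)cc1Br | intermediate
8 | 1,3-dibromo-5-iodo-2-methoxybenzene | COc1c(Br)cc(I)cc1Br | intermediate
9 | 3,5-dibromo-4-methoxybenzoic acid | COc1c(Br)cc(C(=O)O)cc1Br | starting material
10 | 3,5-dibromo-4-methoxybenzoyl chloride | COc1c(Br)cc(C(=O)Cl)cc1Br | intermediate
11 | (3,5-dibromo-4-methoxyphenyl)magnesium chloride | COc1c(Br)cc([Mg]Cl)cc1Br | intermediate
12 | (3,5-dibromo-4-methoxyphenyl)copper (monovalent copper, not isolated) | COc1c(Br)cc([Cu])cc1Br | intermediate
13 | rac-{(2E)-4-[(tert-butyldimethylsilyl)oxy]-3-(3,5-dibromo-4-methoxyphenyl)-1-methoxy-5-(4-methoxyphenyl)-1-oxopent-2-en-2-yl}copper, copper cis to the new aryl group (not isolated) | COC(=O)/C([Cu])=C(/c1cc(Br)c(OC)c(Br)c1)[C@@H](Cc1ccc(OC)cc1)O[Si](C)(C)C(C)(C)C | intermediate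
14 | rac-methyl (2Z)-4-[(tert-butyldimethylsilyl)oxy]-2-(3,5-dibromo-4-methoxybenzoyl)-3-(3,5-dibromo-4-methoxyphenyl)-5-(4-methoxyphenyl)pent-2-enoate | COC(=O)/C(C(=O)c1cc(Br)c(OC)c(Br)c1)=C(/c1cc(Br)c(OC)c(Br)c1)[C@@H](Cc1ccc(OC)cc1)O[Si](C)(C)C(C)(C)C | intermediate
15 | rac-methyl (2Z)-2-(3,5-dibromo-4-methoxybenzoyl)-3-(3,5-dibromo-4-methoxyphenyl)-4-hydroxy-5-(4-methoxyphenyl)pent-2-enoate (not isolated) | COC(=O)/C(C(=O)c1cc(Br)c(OC)c(Br)c1)=C(/c1cc(Br)c(OC)c(Br)c1)[C@@H](Cc1ccc(OC)cc1)O | intermediate
16 | rac-3-(3,5-dibromo-4-methoxybenzoyl)-4-(3,5-dibromo-4-methoxyphenyl)-5-[(4-methoxyphenyl)methyl]furan-2(5H)-one | O=C1O[C@H](Cc2ccc(OC)cc2)C(c2cc(Br)c(OC)c(Br)c2)=C1C(=O)c1cc(Br)c(OC)c(Br)c1 | intermediate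
17 | rac-5-bromo-3-(3,5-dibromo-4-methoxybenzoyl)-4-(3,5-dibromo-4-methoxyphenyl)-5-[(4-methoxyphenyl)methyl]furan-2(5H)-one (not isolated) | O=C1O[C@](Br)(Cc2ccc(OC)cc2)C(c2cc(Br)c(OC)c(Br)c2)=C1C(=O)c1cc(Br)c(OC)c(Br)c1 | intermediate
18 | (5Z)-3-(3,5-dibromo-4-methoxybenzoyl)-4-(3,5-dibromo-4-methoxyphenyl)-5-[(4-methoxyphenyl)methylidene]furan-2(5H)-one | O=C1O/C(=C\c2ccc(OC)cc2)C(c2cc(Br)c(OC)c(Br)c2)=C1C(=O)c1cc(Br)c(OC)c(Br)c1 | intermediate
19 | cadiolide A, (5Z)-3-(3,5-dibromo-4-hydroxybenzoyl)-4-(3,5-dibromo-4-hydroxyphenyl)-5-[(4-hydroxyphenyl)methylidene]furan-2(5H)-one | O=C1O/C(=C\c2ccc(O)cc2)C(c2cc(Br)c(O)c(Br)c2)=C1C(=O)c1cc(Br)c(O)c(Br)c1 | target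

**Totals.** Total step count: 10. Longest linear sequence: 7 steps (6 → 7 → 8 → 11 → 14 → 16 → 18 → 19; steps 3, 4, 6, 7, 8, 9, 10).

**Steps most likely to fail**

1. Step 7. The electron-poor aryl group may transfer from copper too slowly. Acylation of the hindered α-cuprio ester may lag behind its equilibration through the copper allenoate, which erodes the alkene geometry, or the acyl group may end on oxygen. Fallback, from 5 back to 14: the carbocupration is run as before with 11 and CuBr·SMe2, but alkenylcopper 13 is quenched at −78 °C with iodine, the most reactive trap for such species. This should give rac-methyl (2E)-4-[(tert-butyldimethylsilyl)oxy]-3-(3,5-dibromo-4-methoxyphenyl)-2-iodo-5-(4-methoxyphenyl)pent-2-enoate F1 with the geometry frozen. A Nozaki–Hiyama–Kishi coupling of F1 with commercial 3,5-dibromo-4-methoxybenzaldehyde (COc1c(Br)cc(C=O)cc1Br; CrCl2, catalytic NiCl2, DMF, rt) activates the alkenyl iodide in preference to the aryl bromides and keeps the alkene geometry. It should give the allylic alcohol methyl (2Z)-4-[(tert-butyldimethylsilyl)oxy]-2-[(3,5-dibromo-4-methoxyphenyl)(hydroxy)methyl]-3-(3,5-dibromo-4-methoxyphenyl)-5-(4-methoxyphenyl)pent-2-enoate F2 as a diastereomer mixture. Dess–Martin oxidation of the carbinol (CH2Cl2, rt) returns ketone 14.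

2. Step 9. Bromine generated in the radical chain may attack the electron-rich ring C electrophilically, or a second bromination may occur before elimination. Fallback, from 16 back to 18, with no halogen electrophile: silylation of 16 (TBSOTf, Et3N, CH2Cl2, 0 °C) should give the 2-silyloxyfuran (2-{[tert-butyl(dimethyl)silyl]oxy}-4-(3,5-dibromo-4-methoxyphenyl)-5-[(4-methoxyphenyl)methyl]furan-3-yl)(3,5-dibromo-4-methoxyphenyl)methanone F3. Oxidation with dimethyldioxirane (acetone, −78 °C to rt) and mild aqueous work-up opens and recloses the ring to rac-3-(3,5-dibromo-4-methoxybenzoyl)-4-(3,5-dibromo-4-methoxyphenyl)-5-hydroxy-5-[(4-methoxyphenyl)methyl]furan-2(5H)-one F4. Acid-catalysed dehydration (TsOH, toluene, 80 °C) then gives 18, again expected as the more stable (Z) isomer.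

3. Step 1. The arylacetaldehyde may enolise and self-condense, or the thermally fragile lithiated propiolate may decompose before it adds. Fallback, from 2 back to 5: addition of the robust acetylide HC≡CMgBr (THF, 0 °C) should give rac-1-(4-methoxyphenyl)but-3-yn-2-ol F5. Silylation (TBSCl, imidazole, DMF) gives rac-tert-butyl{[1-(4-methoxyphenyl)but-3-yn-2-yl]oxy}dimethylsilane F6. Deprotonation of the terminal alkyne (n-BuLi, THF, −78 °C) and capture with methyl chloroformate installs the ester and gives 5.

**Further compounds**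

F1 | step 7 | rac-methyl (2E)-4-[(tert-butyldimethylsilyl)oxy]-3-(3,5-dibromo-4-methoxyphenyl)-2-iodo-5-(4-methoxyphenyl)pent-2-enoate | COC(=O)/C(I)=C(/c1cc(Br)c(OC)c(Br)c1)[C@@H](Cc1ccc(OC)cc1)O[Si](C)(C)C(C)(C)C
F2 | step 7 | methyl (2Z)-4-[(tert-butyldimethylsilyl)oxy]-2-[(3,5-dibromo-4-methoxyphenyl)(hydroxy)methyl]-3-(3,5-dibromo-4-methoxyphenyl)-5-(4-methoxyphenyl)pent-2-enoate (racemic diastereomer mixture) | COC(=O)/C(C(O)c1cc(Br)c(OC)c(Br)c1)=C(/c1cc(Br)c(OC)c(Br)c1)[C@@H](Cc1ccc(OC)cc1)O[Si](C)(C)C(C)(C)C
F3 | step 9 | (2-{[tert-butyl(dimethyl)silyl]oxy}-4-(3,5-dibromo-4-methoxyphenyl)-5-[(4-methoxyphenyl)methyl]furan-3-yl)(3,5-dibromo-4-methoxyphenyl)methanone | COc1ccc(Cc2oc(O[Si](C)(C)C(C)(C)C)c(C(=O)c3cc(Br)c(OC)c(Br)c3)c2-c2cc(Br)c(OC)c(Br)c2)cc1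
F4 | step 9 | rac-3-(3,5-dibromo-4-methoxybenzoyl)-4-(3,5-dibromo-4-methoxyphenyl)-5-hydroxy-5-[(4-methoxyphenyl)methyl]furan-2(5H)-one | O=C1O[C@](O)(Cc2ccc(OC)cc2)C(c2cc(Br)c(OC)c(Br)c2)=C1C(=O)c1cc(Br)c(OC)c(Br)c1
F5 | step 1 | rac-1-(4-methoxyphenyl)but-3-yn-2-ol | C#C[C@@H](Cc1ccc(OC)cc1)O
F6 | step 1 | rac-tert-butyl{[1-(4-methoxyphenyl)but-3-yn-2-yl]oxy}dimethylsilane | C#C[C@@H](Cc1ccc(OC)cc1)O[Si](C)(C)C(C)(C)C
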